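Readings and results stem from a simulated flask for an exercise; noise was put on by code.

At 180 min Tuesday's flask still held 73.2% of its solid substrate as solid, yet the product gained just 2.1 percentage points in the last 60.0 min. That run is the flask now asked about.

| setting | Tuesday's | flask |
|---|---|---|
| solid substrate | 20 mM | 20 mM |
| second substrate | 20 mM | 20.0 mM |
| protic impurity | 10 mM | 10.0 mM |
| free enzyme | 13 µM | 13 µM |
| temperature | 40 °C | 40 °C |
| remark | the very flask that is asked about, followed so far |  |
| time |  | 5.0 h |

- Tuesday's (time / min: product / %, solid substrate / %): 25.0: 7.3, 85.1; 60.0: 12.7, 79.7; 120: 17.3, 75.7; 180: 19.4, 73.2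

(each reading ± 0.5 percentage points)

- given per volume of solution although it is solid: solid substrate
- removed product is counted in
- at the start none of the solid substrate is in solution
- additions bring no volume worth counting

- summer: at 5.0 h take out 90% of the product then present, then wait 10 h
- dusk: at 5.0 h add second substrate, 50.0% of the amount charged, then wait 10 h
- winter: at 5.0 h add free enzyme, 50.0% of the amount charged, then wait 10 h
- dawn: change nothing and wait 10 h more

* product, in percent of the solid substrate first charged, at 5.0 h
* the remedy with the largest gain of product, or "none" below 2 percentage points (summer / dusk / winter / dawn / none)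
* product present, with what was taken out counted in, in percent of the solid substrate first charged, after summer
* product present, with what was taken out counted in, in percent of the solid substrate first charged, after winter

The last two steps of the readings are equally long, so their gains give r, the ratio of one step's gain to the step before. A rate falling by a constant ratio is a straight line in logarithms, and summing its steps gives the product still to come. Readings scatter by 0.5 points, so r is a rough reading.

r = 0.457, log10 r = −0.340: one power of ten lost every 176 min

still to come after the last reading: 1.8 points

plateau: 21.2%

two steps later, at 5.0 h: 20.8%, leaving 0.37 points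

So dawn gains less than 2 points, and summer counts the same if product does not hold the reaction back.

Charging the decline to the catalyst gives the turnover capacity N, the molecules of product per molecule of free enzyme charged, a turnover number:

N = 326

Winter's 50.0% of fresh enzyme then earns 11 points, but only if it finds the starting medium. That is the weak link. If the protic impurity takes second substrate one for one, and the rate follows second substrate, the flask keeps 5.84 mM, a share of 29.2%. The floor is then 3.1 points, and the middle of the two in logarithms is 5.7 points. On the same assumption dusk multiplies the late tail to 1 point. Winter leads, at 26.9%.

The forecast gives 20.6% now, 20.8% after summer and 30% after winter, a winter figure above this reckoning, picks winter, and holds that “Removing product, adding substrate or waiting adds almost nothing”.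

The flask gives 21.2% at 5.0 h, 22.0% after summer and 27.9% after winter. The gains are 0.86 points for summer, 2.3 points for dusk, 0.86 points for dawn and 6.7 points for winter, the best remedy.

    free enzyme → unfolded enzyme (k = 0.00958 min⁻¹, Ea = 280 kJ mol⁻¹)
    starting material + free enzyme ⇌ starting complex (K = 24.0 L mol⁻¹, k = 1.25 × 10⁵ L mol⁻¹ min⁻¹, Ea = 43.0 kJ mol⁻¹, ΔH = 7.00 kJ mol⁻¹)
    second substrate + starting complex ⇌ ternary complex (K = 33.0 L mol⁻¹, k = 2.50 × 10⁵ L mol⁻¹ min⁻¹, Ea = 30.0 kJ mol⁻¹, ΔH = 6.00 kJ mol⁻¹)
    ternary complex → free enzyme + product (k = 288 min⁻¹, Ea = 70.0 kJ mol⁻¹)
    solid substrate ⇌ starting material, rate k5*(cs5 - [starting material]) while solid is left; crystals form when [starting material] > cs5 (solubility = 1.60 mM, k = 1.80 min⁻¹)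
    second substrate + protic impurity → quenched reagent (k = 2.31 L mol⁻¹ min⁻¹, Ea = 49.0 kJ mol⁻¹)
    (constants at 40 °C)

In this flask second substrate has a half-life of 30 min by its passing with protic impurity into quenched reagent alone, the other concentrations as charged, shorter than the 72 min of free enzyme by unfolding alone, and at 300 min it stands at 29% of its charge. Turnovers per enzyme charged come to 326 in this flask at 5.0 h, 181 for the enzyme added in winter, counting only the gain beyond dawn's, and 283 in the neighbour flask charged with 0.022 mM, which reaches 31.2%.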